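**Retrosynthetic overview**

1. Plakortolide R ⇐ olefin cross-metathesis at C13=C14 as the last step, because the phenyl diene would not survive the alkene hydroperoxidation; the precursor is a bicyclic peroxy-lactone with an oct-7-enyl chain.
2. 1,2-Dioxane ring (formed second) ⇐ C3–O bond by intramolecular peroxy-Michael addition of a C6 tertiary hydroperoxide to a γ,γ-disubstituted butenolide; the cis ring fusion and C3 follow from C4.
3. C6–O bond and C6 configuration ⇐ chiral-acid-catalysed Markovnikov addition of H2O2 to a 1,1-disubstituted alkene (the new step).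
4. Butenolide ring (formed first) ⇐ Z-selective olefination and lactonisation of an α-hydroxy aldehyde ⇐ α-hydroxy ester.
5. C4 and the C4–C5 bond ⇐ enantioselective pyruvate–ene reaction of 2-methyldeca-1,9-diene, itself from 7-bromohept-1-ene and methallylmagnesium chloride.

**Assumptions**

- Numbering: positions are numbered as in the plakortolides (C1 lactone carbonyl, C3 CH–O–O, C4 quaternary lactone carbon, C5 CH2, C6 peroxide carbon, C7–C16 side chain).
- Step 2 may give minor regioisomers with a C6=C7 double bond instead of the exocyclic methylene; they are not separated, because steps 3 and 4 treat them alike and step 5 converts all of them into the same C6 hydroperoxide.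
- Facial control at C6 in step 5 is a proposal; the route is written for the 6S epimer, and any 6R epimer is removed by chromatography after step 6, where the two bicyclic peroxides are diastereomers.

**Route**

Step 1
Reactants: 1 7-bromohept-1-ene; 2 (2-methylprop-2-en-1-yl)magnesium chloride
Product: 3 2-methyldeca-1,9-diene
Conditions: Li2CuCl4 (2 mol%), THF, −20 °C → rt
Reagents that add atoms: none
Why: Copper-catalysed Kochi-type sp3–sp3 cross-coupling of an allylic Grignard reagent with a primary alkyl bromide is fast and leaves the remote vinyl group untouched; no stereocentre is formed.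

Step 2
Reactants: 3 2-methyldeca-1,9-diene; 4 methyl 2-oxopropanoate (methyl pyruvate)
Product: 5 methyl (2S)-2-hydroxy-2-methyl-4-methylidenedodec-11-enoate
Conditions: [Cu((S,S)-t-Bu-box)](SbF6)2 (10 mol%; t-Bu-box = 2,2'-(propane-2,2-diyl)bis(4-tert-butyl-4,5-dihydrooxazole)), 3 (2 equiv, excess recovered), CH2Cl2, 40 °C
Reagents that add atoms: none
Why: Catalytic enantioselective carbonyl-ene (ketone-ene) reaction, in which pyruvate is held as a five-membered chelate on the square-planar divalent-copper bis(oxazoline) complex, one carbonyl face is shielded by a tert-butyl group, and only the nucleophilic 1,1-disubstituted alkene (not the vinyl group) attacks with transfer of an allylic hydrogen, forming the C4–C5 bond and setting C4 as S (the antipodal ligand is used should the facial sense prove opposite).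

Step 3
Reactants: 5 methyl (2S)-2-hydroxy-2-methyl-4-methylidenedodec-11-enoate
Product: 6 (2S)-2-hydroxy-2-methyl-4-methylidenedodec-11-enal
Conditions: i-Bu2AlH (2.2 equiv), CH2Cl2, −78 °C; aq. potassium sodium tartrate work-up
Reagents that add atoms: none
Why: Partial reduction of the ester with i-Bu2AlH at −78 °C stops at the tetrahedral aluminium hemiacetal, which is stabilised by chelation to the neighbouring aluminium alkoxide and releases the aldehyde only on work-up; C4 is not touched.

Step 4
Reactants: 6 (2S)-2-hydroxy-2-methyl-4-methylidenedodec-11-enal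
Product: 8 (5S)-5-methyl-5-(2-methylidenedec-9-en-1-yl)furan-2(5H)-one, via Z-hydroxy-enoate 7 (not isolated)
Conditions: (CF3CH2O)2P(O)CH2CO2Me, KN(SiMe3)2, 18-crown-6, THF, −78 °C; then p-TsOH (cat.), CH2Cl2, rt
Reagents that add atoms: methyl 2-[bis(2,2,2-trifluoroethoxy)phosphoryl]acetate, COC(=O)CP(=O)(OCC(F)(F)F)OCC(F)(F)F
Why: The Still–Gennari variant of the Horner–Wadsworth–Emmons olefination gives the Z-enoate, whose tertiary hydroxyl sits next to the ester and closes the butenolide by acid-catalysed lactonisation; C4 is not touched.

Step 5
Reactants: 8 (5S)-5-methyl-5-(2-methylidenedec-9-en-1-yl)furan-2(5H)-one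
Product: 9 (5S)-5-[(2S)-2-hydroperoxy-2-methyldec-9-en-1-yl]-5-methylfuran-2(5H)-one
Conditions: anhydrous H2O2 (ca. 3 M in Et2O, 5 equiv), confined chiral imidodiphosphorimidate Brønsted acid (IDPi, 5 mol%), CH2Cl2, −20 °C → 0 °C
Reagents that add atoms: hydrogen peroxide, OO
Why: Proposed new method: chiral-Brønsted-acid-catalysed Markovnikov hydroperoxidation of an unactivated alkene, in which the confined acid protonates the terminal CH2 while H2O2, hydrogen-bonded to the catalyst anion, captures the developing tertiary C6 cation from the opposite face inside the chiral pocket (concerted termolecular addition), so that the vinyl group (secondary cation) and the electron-poor butenolide are not touched, the C6–O bond is formed with H2O2 as the only added reagent, and C6 is set as S by catalyst control over the two very different alkene substituents (n-alkenyl chain against the bulky butenolide-CH2; the acid antipode matched to 4S is chosen by screening), the closest known reaction types being the mineral-acid-mediated addition of H2O2 to branched alkenes that gives tert-alkyl hydroperoxides and the confined-acid-catalysed enantioselective intramolecular hydroalkoxylation of unactivated 1,1-disubstituted alkenes.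

Step 6
Reactants: 9 (5S)-5-[(2S)-2-hydroperoxy-2-methyldec-9-en-1-yl]-5-methylfuran-2(5H)-one
Product: 10 (3S,4S,6S)-3,6-epidioxy-4,6-dimethyltetradec-13-en-4-olide
Conditions: Et2NH (0.5 equiv), CF3CH2OH, rt
Reagents that add atoms: none
Why: Amine-mediated intramolecular peroxy-oxa-Michael addition (6-exo-trig) of the hydroperoxide to the butenolide forms the C3–O bond and the 1,2-dioxane ring, the protic fluoro-alcohol protonating the enolate before it can expel alkoxide; the tether on C4 can reach C3 only from its own face, so the rings are cis-fused and C3 is set as S, while C6 is not touched.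

Step 7
Reactants: 10 (3S,4S,6S)-3,6-epidioxy-4,6-dimethyltetradec-13-en-4-olide; 11 [(1E)-buta-1,3-dien-1-yl]benzene
Product: 12 plakortolide R [(3S,4S,6S,13E,15E)-3,6-epidioxy-4,6-dimethyl-16-phenylhexadeca-13,15-dien-4-olide]
Conditions: 11 (3 equiv), second-generation Hoveyda–Grubbs catalyst RuCl2(H2IMes)(=CH-C6H4-2-O-i-Pr) (5 mol%), CH2Cl2, 40 °C; then I2 (2 mol%), CH2Cl2, daylight, rt
Reagents that add atoms: none
Why: Olefin cross-metathesis between the monosubstituted alkene of 10 and the unhindered terminal alkene of the diene (its internal, phenyl-conjugated alkene reacts more slowly) releases ethene and favours the 13E geometry, the iodine-catalysed equilibration converging residual 13Z isomer on the E,E-diene; ruthenium carbenes tolerate dialkyl peroxides and no stereocentre is touched.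

**Compound list**

1 | 7-bromohept-1-ene | C=CCCCCCBr | starting material
2 | (2-methylprop-2-en-1-yl)magnesium chloride | C=C(C)C[Mg]Cl | starting material
3 | 2-methyldeca-1,9-diene | C=C(C)CCCCCCC=C | intermediate
4 | methyl 2-oxopropanoate (methyl pyruvate) | CC(=O)C(=O)OC | starting material
5 | methyl (2S)-2-hydroxy-2-methyl-4-methylidenedodec-11-enoate | COC(=O)[C@@](C)(O)CC(=C)CCCCCCC=C | intermediate
6 | (2S)-2-hydroxy-2-methyl-4-methylidenedodec-11-enal | O=C[C@@](C)(O)CC(=C)CCCCCCC=C | intermediate
7 | methyl (2Z,4S)-4-hydroxy-4-methyl-6-methylidenetetradeca-2,13-dienoate (formed in the flask) | COC(=O)/C=C\[C@@](C)(O)CC(=C)CCCCCCC=C | intermediate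
8 | (5S)-5-methyl-5-(2-methylidenedec-9-en-1-yl)furan-2(5H)-one | C=C(CCCCCCC=C)C[C@]1(C)OC(=O)C=C1 | intermediate
9 | (5S)-5-[(2S)-2-hydroperoxy-2-methyldec-9-en-1-yl]-5-methylfuran-2(5H)-one | C[C@](OO)(CCCCCCC=C)C[C@]1(C)OC(=O)C=C1 | intermediate
10 | (3S,4S,6S)-3,6-epidioxy-4,6-dimethyltetradec-13-en-4-olide (1,2-dioxane with O–O between C3 and C6, cis-fused to the C1–C4 γ-lactone, oct-7-enyl on C6) | C[C@]1(CCCCCCC=C)C[C@]2(C)OC(=O)C[C@@H]2OO1 | intermediate
11 | [(1E)-buta-1,3-dien-1-yl]benzene | C=C/C=C/c1ccccc1 | starting material
12 | plakortolide R, (3S,4S,6S,13E,15E)-3,6-epidioxy-4,6-dimethyl-16-phenylhexadeca-13,15-dien-4-olide | C[C@]1(CCCCCC/C=C/C=C/c2ccccc2)C[C@]2(C)OC(=O)C[C@@H]2OO1 | target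

**Step count and risks**

Total step count: 7. Longest linear sequence: 7 steps (1 → 12).

The three steps most likely to fail:

Risk at step 2 (ene reaction). Pyruvate is a sluggish enophile, the acyclic alkene may react slowly or twice, and the enantiomeric excess is not assured. The fallback buys the C4 stereocentre and forms the C5–C6 bond instead; it sets out from 1 and comes back to the route at 6. Bromide 1 is converted with Mg in THF into hept-6-en-1-ylmagnesium bromide F1, which is alkylated with 2,3-dibromoprop-1-ene (CuI cat.) to give 2-bromodeca-1,9-diene F2. Mg in THF turns this into (deca-1,9-dien-2-yl)magnesium bromide F3. With CuI (10 mol%), F3 opens commercial (2R)-(2-methyloxiran-2-yl)methanol (first deprotonated with i-PrMgCl) at the epoxide CH2 to give (2S)-2-methyl-4-methylidenedodec-11-ene-1,2-diol F4. TEMPO (cat.) with PhI(OAc)2 in CH2Cl2 oxidises only the primary alcohol and delivers aldehyde 6, which also bypasses step 3.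

Risk at step 5 (the proposed new hydroperoxidation). The acid may be levelled by ether and H2O2 so that conversion is low, the facial control at C6 may be poor, or the hydroperoxide may undergo acid-induced cleavage. The fallback is known chemistry that replaces the ionic addition by a radical one; it sets out from 8 and comes back at 9. Cobalt-catalysed aerobic hydroperoxysilylation of 8 uses Co(thd)2 (cobalt bis(2,2,6,6-tetramethylheptane-3,5-dionate), divalent cobalt, 5 mol%), O2 (1 atm) and Et3SiH in ClCH2CH2Cl at rt. It is stopped at partial conversion, because the 1,1-disubstituted alkene reacts faster than the vinyl group, and gives (5S)-5-methyl-5-{2-methyl-2-[(triethylsilyl)peroxy]dec-9-en-1-yl}furan-2(5H)-one F5 as a roughly 1:1 mixture at C6. HCl (cat.) in MeOH removes the silyl group and returns 9 together with its 6R epimer, which is separated after step 6.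

Risk at step 7 (cross-metathesis with the diene). The carbene may also attack the internal alkene of 11 and give a truncated styrene, and the E/Z ratio at C13 may be modest. The fallback builds the diene in two bond-forming events; it sets out from 10 and comes back at 12. Cross-metathesis of 10 with 4,4,5,5-tetramethyl-2-vinyl-1,3,2-dioxaborolane, using the second-generation Grubbs catalyst RuCl2(H2IMes)(PCy3)(=CHPh) in CH2Cl2 at 40 °C, has no competing internal alkene. It gives (3S,4S,6S,13E)-3,6-epidioxy-4,6-dimethyl-14-(4,4,5,5-tetramethyl-1,3,2-dioxaborolan-2-yl)tetradec-13-en-4-olide F6. Suzuki–Miyaura coupling of F6 with [(E)-2-bromoethenyl]benzene (Pd(PPh3)4, a zerovalent palladium complex, aq. K3PO4, THF, rt) then gives 12 with both double bonds E.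

**Further compounds**

F1 | step 2 | hept-6-en-1-ylmagnesium bromide | C=CCCCCC[Mg]Br
F2 | step 2 | 2-bromodeca-1,9-diene | C=C(Br)CCCCCCC=C
F3 | step 2 | (deca-1,9-dien-2-yl)magnesium bromide | C=C([Mg]Br)CCCCCCC=C
F4 | step 2 | (2S)-2-methyl-4-methylidenedodec-11-ene-1,2-diol | C[C@@](O)(CO)CC(=C)CCCCCCC=C
F5 | step 5 | (5S)-5-methyl-5-{2-methyl-2-[(triethylsilyl)peroxy]dec-9-en-1-yl}furan-2(5H)-one (mixture of C6 epimers) | CC[Si](CC)(CC)OOC(C)(CCCCCCC=C)C[C@]1(C)OC(=O)C=C1
F6 | step 7 | (3S,4S,6S,13E)-3,6-epidioxy-4,6-dimethyl-14-(4,4,5,5-tetramethyl-1,3,2-dioxaborolan-2-yl)tetradec-13-en-4-olide | C[C@]1(CCCCCC/C=C/B3OC(C)(C)C(C)(C)O3)C[C@]2(C)OC(=O)C[C@@H]2OO1
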